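## Retrosynthetic overview

1. Target ⇐ 15-O-TBDPS ether ⇐ macrocyclic 3-hydroxy-1-ketone by Evans–Tishchenko reduction with acetaldehyde, which sets C1 anti to C3 and puts the acetate on O3.
2. 10-membered carbocycle (formed last) ⇐ intramolecular Ni/Cr coupling of a C10 (Z)-vinyl iodide with a C1 aldehyde, then oxidation.
3. Key C7–C8 bond ⇐ intermolecular Zn-Barbier allylation of (Z)-3-iodobut-2-enal with a 3-(bromomethyl)butenolide; this gives the α-methylene-γ-lactone and C7/C8, and a Mitsunobu inversion with tiglic acid corrects C8.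
4. Bromobutenolide (first ring, by RCM of an acrylate) ⇐ (Z)-vinyl iodide from directed hydroalumination/iodination; C6 by Sharpless kinetic resolution, C3 by CBS reduction.
5. Ring order: butenolide → α-methylene-γ-lactone → cyclodecadiene.

Assumption: germacrane-type locants are used throughout (C1 carbinol, C3 acetoxy carbon, C4=C5 bearing C15H2O, C6 lactone O-carbon, C7, C8 tiglate carbon, C9=C10 bearing C14H3, C11–C13 methylene-lactone carbons); the target is then (1S,3S,6R,7R,8R,4Z,9Z).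

Abbreviations: TBS = tert-butyldimethylsilyl, TBDPS = tert-butyldiphenylsilyl, TES = triethylsilyl, PMB = 4-methoxybenzyl.

## Route

Step 1
Reactants: 1 propane-1,3-diol
Product: 2 3-[(4-methoxybenzyl)oxy]propan-1-ol
Conditions: NaH (1 equiv), PMBCl (1 equiv), diol (3 equiv), cat. Bu4NI, THF/DMF, 0 °C → rt
Reagents that add atoms: 4-methoxybenzyl chloride, COc1ccc(CCl)cc1
Why: Williamson mono-etherification; excess symmetric diol suppresses bis-alkylation.

Step 2
Reactants: 2 3-[(4-methoxybenzyl)oxy]propan-1-ol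
Product: 3 3-[(4-methoxybenzyl)oxy]propanal
Conditions: Dess–Martin periodinane, NaHCO3, CH2Cl2, 0 °C → rt
Reagents that add atoms: none
Why: Dess–Martin oxidation stops at the aldehyde under buffered conditions that do not eliminate the β-alkoxy group.

Step 3
Reactants: 4 ethyl 2-(hydroxymethyl)prop-2-enoate
Product: 5 ethyl 2-{[(tert-butyldimethylsilyl)oxy]methyl}prop-2-enoate
Conditions: TBSCl, imidazole, DMF, 0 °C → rt
Reagents that add atoms: tert-butyldimethylsilyl chloride, CC(C)(C)[Si](C)(C)Cl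
Why: standard silylation of a primary allylic alcohol.

Step 4
Reactants: 5 ethyl 2-{[(tert-butyldimethylsilyl)oxy]methyl}prop-2-enoate
Product: 6 2-{[(tert-butyldimethylsilyl)oxy]methyl}prop-2-enoic acid
Conditions: LiOH·H2O, THF/H2O, 0 °C → rt; then 1 M HCl to pH 4
Reagents that add atoms: lithium hydroxide, [Li+].[OH-]
Why: saponification; the TBS ether survives cold aqueous LiOH and a brief mild acidification.

Step 5
Reactants: 7 prop-2-yn-1-ol
Product: 8 tert-butyl(diphenyl)(prop-2-yn-1-yloxy)silane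
Conditions: TBDPSCl, imidazole, CH2Cl2, 0 °C → rt
Reagents that add atoms: tert-butyldiphenylsilyl chloride, CC(C)(C)[Si](Cl)(c1ccccc1)c1ccccc1
Why: silylation; this robust ether (the future O15) is carried to the last step.

Step 6
Reactants: 8 tert-butyl(diphenyl)(prop-2-yn-1-yloxy)silane; 9 (E)-but-2-enal
Product: 11 rac-(5E)-1-[(tert-butyldiphenylsilyl)oxy]hept-5-en-2-yn-4-ol, via lithium acetylide 10 (not isolated)
Conditions: n-BuLi, THF, −78 °C; then 9, −78 → −20 °C; aq. NH4Cl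
Reagents that add atoms: none
Why: acetylide 1,2-addition to the enal builds C4–C7 (C6 racemic); the propenyl group is the later RCM handle.

Step 7
Reactants: 11 rac-(5E)-1-[(tert-butyldiphenylsilyl)oxy]hept-5-en-2-yn-4-ol
Product: 12 (4S,5E)-1-[(tert-butyldiphenylsilyl)oxy]hept-5-en-2-yn-4-ol
Conditions: Ti(OiPr)4 (0.2 equiv), L-(+)-DIPT (0.24 equiv), t-BuOOH (0.6 equiv), 4 Å MS, CH2Cl2, −20 °C, to about 55–60 % conversion
Reagents that add atoms: none
Why: Sharpless kinetic resolution; with L-(+)-tartrate the (R)-carbinol is epoxidised fast, leaving the (S)-alcohol (yield ≤ 45 %), which sets C6.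

Step 8
Reactants: 12 (4S,5E)-1-[(tert-butyldiphenylsilyl)oxy]hept-5-en-2-yn-4-ol
Product: 14 (2Z,4S,5E)-1-[(tert-butyldiphenylsilyl)oxy]-2-iodohepta-2,5-dien-4-ol, via cyclic vinylalanate 13 (not isolated)
Conditions: Red-Al, THF, −20 → 0 °C; EtOAc; then I2, THF, −78 °C
Reagents that add atoms: iodine, II
Why: hydroxyl-directed trans-hydroalumination puts Al on the distal alkyne carbon (C4) in a five-membered alanate, and iodinolysis with retention gives the vinyl iodide with I cis to C6; this fixes the C4=C5 geometry (kept cold to avoid allene formation).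

Step 9
Reactants: 14 (2Z,4S,5E)-1-[(tert-butyldiphenylsilyl)oxy]-2-iodohepta-2,5-dien-4-ol
Product: 15 triethylsilyl ether of 14
Conditions: TESCl, imidazole, CH2Cl2, 0 °C
Reagents that add atoms: triethylsilyl chloride, CC[Si](Cl)(CC)CC
Why: temporary protection of O6 that can later be removed in the presence of TBS and TBDPS.

Step 10
Reactants: 15 triethylsilyl ether of 14; 3 3-[(4-methoxybenzyl)oxy]propanal
Product: 16 (4Z,6S,7E)-1-[(4-methoxybenzyl)oxy]-4-{[(tert-butyldiphenylsilyl)oxy]methyl}-6-[(triethylsilyl)oxy]nona-4,7-dien-3-ol (3RS mixture)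
Conditions: CrCl2 (5 equiv), NiCl2 (2 mol %), DMSO, rt
Reagents that add atoms: none
Why: Nozaki–Hiyama–Kishi coupling forms C3–C4 with retention of olefin geometry (C3 cis to C6); the C3 epimers converge in the next step.

Step 11
Reactants: 16 NHK adduct (3RS)
Product: 17 (4Z,6S,7E)-1-[(4-methoxybenzyl)oxy]-4-{[(tert-butyldiphenylsilyl)oxy]methyl}-6-[(triethylsilyl)oxy]nona-4,7-dien-3-one
Conditions: Dess–Martin periodinane, NaHCO3, CH2Cl2, 0 °C → rt
Reagents that add atoms: none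
Why: Dess–Martin oxidation of the allylic alcohol gives the α-branched enone without touching the silyl or PMB ethers.

Step 12
Reactants: 17 enone
Product: 18 (3S,4Z,6S,7E)-1-[(4-methoxybenzyl)oxy]-4-{[(tert-butyldiphenylsilyl)oxy]methyl}-6-[(triethylsilyl)oxy]nona-4,7-dien-3-ol
Conditions: (R)-Me-CBS (1 equiv), catecholborane, toluene, −78 °C
Reagents that add atoms: none
Why: Corey–Bakshi–Shibata reduction; the α-branched alkenyl group is the large substituent and CH2CH2OPMB the small one, so the (R)-catalyst gives the 3S alcohol.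

Step 13
Reactants: 18 (3S)-allylic alcohol
Product: 19 3-O-TBS ether of 18
Conditions: TBSOTf, 2,6-lutidine, CH2Cl2, −78 °C
Reagents that add atoms: tert-butyldimethylsilyl triflate, CC(C)(C)[Si](C)(C)OS(=O)(=O)C(F)(F)F
Why: silylation of the hindered secondary alcohol; O3 stays masked until the Evans–Tishchenko step.

Step 14
Reactants: 19 3-O-TBS ether of 18
Product: 20 (3S,4Z,6S,7E)-3-[(tert-butyldimethylsilyl)oxy]-4-{[(tert-butyldiphenylsilyl)oxy]methyl}-1-[(4-methoxybenzyl)oxy]nona-4,7-dien-6-ol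
Conditions: PPTS (0.2 equiv), MeOH/CH2Cl2, 0 °C
Reagents that add atoms: none
Why: selective solvolysis; a secondary TES ether cleaves far faster than secondary TBS or primary TBDPS.

Step 15
Reactants: 20 C6 alcohol; 6 2-{[(tert-butyldimethylsilyl)oxy]methyl}prop-2-enoic acid
Product: 21 6-O-{2-[(tert-butyldimethylsilyloxy)methyl]acryloyl} ester of 20
Conditions: DCC, DMAP (cat.), CH2Cl2, 0 °C → rt
Reagents that add atoms: none
Why: Steglich esterification brings in C11–C13 under neutral conditions.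

Step 16
Reactants: 21 acrylate ester
Product: 22 (5R)-3-{[(tert-butyldimethylsilyl)oxy]methyl}-5-[(1Z,3S)-3-[(tert-butyldimethylsilyl)oxy]-2-{[(tert-butyldiphenylsilyl)oxy]methyl}-5-[(4-methoxybenzyl)oxy]pent-1-en-1-yl]furan-2(5H)-one
Conditions: Grubbs II (5 mol %), CH2Cl2 (0.01 M), 40 °C
Reagents that add atoms: none
Why: ring-closing metathesis between the propenyl group and the acrylate forms the butenolide (ring 1) and expels propene; the hindered trisubstituted C4=C5 alkene does not react.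

Step 17
Reactants: 22 silyloxymethyl butenolide
Product: 23 (5R)-3-(hydroxymethyl)butenolide (22 with the C13 O-TBS removed)
Conditions: HF·pyridine, pyridine, THF, 0 °C
Reagents that add atoms: none
Why: selective desilylation; the primary allylic TBS ether cleaves well before the secondary TBS and the TBDPS ethers.

Step 18
Reactants: 23 hydroxymethyl butenolide
Product: 24 (5R)-3-(bromomethyl)-5-[(1Z,3S)-3-[(tert-butyldimethylsilyl)oxy]-2-{[(tert-butyldiphenylsilyl)oxy]methyl}-5-[(4-methoxybenzyl)oxy]pent-1-en-1-yl]furan-2(5H)-one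
Conditions: CBr4, PPh3, CH2Cl2, 0 °C
Reagents that add atoms: carbon tetrabromide, BrC(Br)(Br)Br
Why: Appel bromination under neutral conditions, safe for the base-sensitive γ-alkenyl butenolide.

Step 19
Reactants: 25 but-2-yn-1-ol
Product: 27 (2Z)-3-iodobut-2-en-1-ol, via cyclic vinylalanate 26 (not isolated)
Conditions: Red-Al, THF, 0 °C → rt; EtOAc; then I2, −78 °C
Reagents that add atoms: iodine, II
Why: the same directed trans-hydroalumination/iodination; iodine ends cis to CH2OH, which is the future C9=C10 geometry.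

Step 20
Reactants: 27 (2Z)-3-iodobut-2-en-1-ol
Product: 28 (2Z)-3-iodobut-2-enal
Conditions: activated MnO2, CH2Cl2, rt, dark; used at once
Reagents that add atoms: none
Why: neutral MnO2 oxidation of the allylic alcohol without Z/E isomerisation.

Step 21
Reactants: 24 bromomethyl butenolide; 28 (2Z)-3-iodobut-2-enal
Product: 30 (4R,5R)-4-[(1R,2Z)-1-hydroxy-3-iodobut-2-en-1-yl]-3-methylidene-5-[(1Z,3S)-3-[(tert-butyldimethylsilyl)oxy]-2-{[(tert-butyldiphenylsilyl)oxy]methyl}-5-[(4-methoxybenzyl)oxy]pent-1-en-1-yl]oxolan-2-one, via allylzinc bromide 29 (not isolated)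
Conditions: Zn dust (5 equiv), THF/sat. aq. NH4Cl, rt
Reagents that add atoms: none
Why: Barbier carbonyl allylation forms C7–C8 and the exo-methylene lactone by SE2′ through a closed chair transition state. The aldehyde adds to C7 anti to the C6 side chain (trans lactone, 7R), and the ring-enforced E-type allyl geometry gives anti topicity, so the C8 carbinol is epimeric to the target.

Step 22
Reactants: 30 Barbier adduct; 31 tiglic acid
Product: 32 8-O-tiglate with inverted C8: (4S,5R)-4-[(1S,2Z)-3-iodo-1-{[(2E)-2-methylbut-2-enoyl]oxy}but-2-en-1-yl]-3-methylidene-5-[same C6 side chain]oxolan-2-one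
Conditions: PPh3, DIAD, tiglic acid (3 equiv each), toluene/THF, 0 °C → rt
Reagents that add atoms: none
Why: Mitsunobu esterification proceeds by SN2 inversion, installing the tiglate and the target C8 configuration in one step.

Step 23
Reactants: 32 tiglate
Product: 33 C1 primary alcohol (32 without PMB)
Conditions: DDQ, CH2Cl2/pH 7 buffer, 0 °C
Reagents that add atoms: none
Why: oxidative PMB cleavage is orthogonal to the silyl ethers, esters, vinyl iodide and methylene lactone.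

Step 24
Reactants: 33 C1 alcohol
Product: 34 C1 aldehyde (β-silyloxy aldehyde)
Conditions: Dess–Martin periodinane, NaHCO3, CH2Cl2, 0 °C
Reagents that add atoms: none
Why: buffered Dess–Martin oxidation gives the aldehyde without β-elimination of the silyloxy group.

Step 25
Reactants: 34 iodo-aldehyde
Product: 35 macrocyclic allylic alcohol (10-membered ring; C3, C6, C7, C8 as in the target; C1 epimers)
Conditions: CrCl2 (10 equiv), NiCl2 (10 mol %), DMSO/THF, rt, syringe-pump addition to 2 mM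
Reagents that add atoms: none
Why: intramolecular Nozaki–Hiyama–Kishi reaction closes C1–C10 (ring 2) with retention of the Z-olefin; the C1 configuration is irrelevant because it is oxidised next.

Step 26
Reactants: 35 macrocyclic alcohols
Product: 36 macrocyclic (Z)-enone (C1 ketone)
Conditions: Dess–Martin periodinane, NaHCO3, CH2Cl2, 0 °C
Reagents that add atoms: none
Why: Dess–Martin oxidation converges both epimers to one enone.

Step 27
Reactants: 36 enone
Product: 37 macrocyclic 3-hydroxy-1-ketone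
Conditions: 48 % aq. HF/MeCN (1:19), 0 °C, monitored
Reagents that add atoms: none
Why: selective acidic desilylation; the secondary TBS ether cleaves while the primary TBDPS ether survives, and the mild acid avoids retro-aldol or elimination.

Step 28
Reactants: 37 3-hydroxy-1-ketone
Product: 38 15-O-TBDPS ether of the target (1S,3S,6R,7R,8R)
Conditions: MeCHO (10 equiv), SmI2 (0.3 equiv, premixed with MeCHO), THF, −10 °C
Reagents that add atoms: acetaldehyde, CC=O
Why: Evans–Tishchenko reduction; the Sm-bound hemiacetal on O3 delivers hydride intramolecularly to C1, giving the 1,3-anti (1S) alcohol and leaving the acetate on O3.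

Step 29
Reactants: 38 15-O-TBDPS ether of the target
Product: 39 target
Conditions: HF·pyridine, pyridine, THF, 0 °C → rt
Reagents that add atoms: none
Why: buffered fluoride desilylation releases the C15 alcohol without acetyl migration or attack on the methylene lactone.

## Compound list

1 | propane-1,3-diol | OCCCO | starting material
2 | 3-[(4-methoxybenzyl)oxy]propan-1-ol | OCCCOCc1ccc(OC)cc1 | intermediate
3 | 3-[(4-methoxybenzyl)oxy]propanal | O=CCCOCc1ccc(OC)cc1 | intermediate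
4 | ethyl 2-(hydroxymethyl)prop-2-enoate | C=C(CO)C(=O)OCC | starting material
5 | ethyl 2-{[(tert-butyldimethylsilyl)oxy]methyl}prop-2-enoate | C=C(CO[Si](C)(C)C(C)(C)C)C(=O)OCC | intermediate
6 | 2-{[(tert-butyldimethylsilyl)oxy]methyl}prop-2-enoic acid | C=C(CO[Si](C)(C)C(C)(C)C)C(=O)O | intermediate
7 | prop-2-yn-1-ol | C#CCO | starting material
8 | tert-butyl(diphenyl)(prop-2-yn-1-yloxy)silane | C#CCO[Si](c1ccccc1)(c1ccccc1)C(C)(C)C | intermediate
9 | (E)-but-2-enal | C/C=C/C=O | starting material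
10 | lithium acetylide of 8 | [Li]C#CCO[Si](c1ccccc1)(c1ccccc1)C(C)(C)C | intermediate
11 | rac-(5E)-1-[(tert-butyldiphenylsilyl)oxy]hept-5-en-2-yn-4-ol | C/C=C/C(O)C#CCO[Si](c1ccccc1)(c1ccccc1)C(C)(C)C | intermediate
12 | (4S,5E)-1-[(tert-butyldiphenylsilyl)oxy]hept-5-en-2-yn-4-ol | C/C=C/[C@H](O)C#CCO[Si](c1ccccc1)(c1ccccc1)C(C)(C)C | intermediate
13 | sodium cyclic vinylalanate of 12 (Al on C4, O6–Al chelate) | C/C=C/[C@@H]1O[Al-](OCCOC)(OCCOC)C(CO[Si](c2ccccc2)(c2ccccc2)C(C)(C)C)=C1.[Na+] | intermediate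
14 | (2Z,4S,5E)-1-[(tert-butyldiphenylsilyl)oxy]-2-iodohepta-2,5-dien-4-ol | C/C=C/[C@H](O)/C=C(\I)CO[Si](c1ccccc1)(c1ccccc1)C(C)(C)C | intermediate
15 | triethylsilyl ether of 14 | C/C=C/[C@H](O[Si](CC)(CC)CC)/C=C(\I)CO[Si](c1ccccc1)(c1ccccc1)C(C)(C)C | intermediate
16 | (4Z,6S,7E)-1-(PMB-oxy)-4-[(TBDPS-oxy)methyl]-6-(TES-oxy)nona-4,7-dien-3-ol (3RS) | C/C=C/[C@H](O[Si](CC)(CC)CC)/C=C(/CO[Si](c1ccccc1)(c1ccccc1)C(C)(C)C)C(O)CCOCc1ccc(OC)cc1 | intermediate
17 | (4Z,6S,7E)-1-(PMB-oxy)-4-[(TBDPS-oxy)methyl]-6-(TES-oxy)nona-4,7-dien-3-one | C/C=C/[C@H](O[Si](CC)(CC)CC)/C=C(/CO[Si](c1ccccc1)(c1ccccc1)C(C)(C)C)C(=O)CCOCc1ccc(OC)cc1 | intermediate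
18 | (3S,4Z,6S,7E)-1-(PMB-oxy)-4-[(TBDPS-oxy)methyl]-6-(TES-oxy)nona-4,7-dien-3-ol | C/C=C/[C@H](O[Si](CC)(CC)CC)/C=C(/CO[Si](c1ccccc1)(c1ccccc1)C(C)(C)C)[C@@H](O)CCOCc1ccc(OC)cc1 | intermediate
19 | 3-O-TBS ether of 18 | C/C=C/[C@H](O[Si](CC)(CC)CC)/C=C(/CO[Si](c1ccccc1)(c1ccccc1)C(C)(C)C)[C@@H](O[Si](C)(C)C(C)(C)C)CCOCc1ccc(OC)cc1 | intermediate
20 | (3S,4Z,6S,7E)-3-(TBS-oxy)-4-[(TBDPS-oxy)methyl]-1-(PMB-oxy)nona-4,7-dien-6-ol | C/C=C/[C@H](O)/C=C(/CO[Si](c1ccccc1)(c1ccccc1)C(C)(C)C)[C@@H](O[Si](C)(C)C(C)(C)C)CCOCc1ccc(OC)cc1 | intermediate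
21 | 6-O-{2-[(TBS-oxy)methyl]acryloyl} ester of 20 | C/C=C/[C@H](OC(=O)C(=C)CO[Si](C)(C)C(C)(C)C)/C=C(/CO[Si](c1ccccc1)(c1ccccc1)C(C)(C)C)[C@@H](O[Si](C)(C)C(C)(C)C)CCOCc1ccc(OC)cc1 | intermediate
22 | (5R)-3-[(TBS-oxy)methyl]-5-[(1Z,3S)-3-(TBS-oxy)-2-[(TBDPS-oxy)methyl]-5-(PMB-oxy)pent-1-en-1-yl]furan-2(5H)-one | O=C1O[C@H](/C=C(/CO[Si](c2ccccc2)(c2ccccc2)C(C)(C)C)[C@@H](O[Si](C)(C)C(C)(C)C)CCOCc2ccc(OC)cc2)C=C1CO[Si](C)(C)C(C)(C)C | intermediate
23 | (5R)-3-(hydroxymethyl) analogue of 22 | O=C1O[C@H](/C=C(/CO[Si](c2ccccc2)(c2ccccc2)C(C)(C)C)[C@@H](O[Si](C)(C)C(C)(C)C)CCOCc2ccc(OC)cc2)C=C1CO | intermediate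
24 | (5R)-3-(bromomethyl) analogue of 22 | O=C1O[C@H](/C=C(/CO[Si](c2ccccc2)(c2ccccc2)C(C)(C)C)[C@@H](O[Si](C)(C)C(C)(C)C)CCOCc2ccc(OC)cc2)C=C1CBr | intermediate
25 | but-2-yn-1-ol | CC#CCO | starting material
26 | sodium cyclic vinylalanate of 25 | CC1=CCO[Al-]1(OCCOC)OCCOC.[Na+] | intermediate
27 | (2Z)-3-iodobut-2-en-1-ol | C/C(I)=C/CO | intermediate
28 | (2Z)-3-iodobut-2-enal | C/C(I)=C/C=O | intermediate
29 | allylzinc bromide of 24 | O=C1O[C@H](/C=C(/CO[Si](c2ccccc2)(c2ccccc2)C(C)(C)C)[C@@H](O[Si](C)(C)C(C)(C)C)CCOCc2ccc(OC)cc2)C=C1C[Zn]Br | intermediate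
30 | Barbier adduct, (4R,5R)-4-[(1R,2Z)-1-hydroxy-3-iodobut-2-en-1-yl]-3-methylidene-5-[side chain as in 24]oxolan-2-one (C8 epimeric to the target) | C=C1C(=O)O[C@H](/C=C(/CO[Si](c2ccccc2)(c2ccccc2)C(C)(C)C)[C@@H](O[Si](C)(C)C(C)(C)C)CCOCc2ccc(OC)cc2)[C@H]1[C@@H](O)/C=C(\I)C | intermediate
31 | tiglic acid, (2E)-2-methylbut-2-enoic acid | C/C=C(\C)C(=O)O | starting material
32 | 8-O-tiglate of inverted 30, (4S,5R)-oxolan-2-one with (1S,2Z)-3-iodo-1-(tigloyloxy)but-2-en-1-yl (C8 as in the target) | C=C1C(=O)O[C@H](/C=C(/CO[Si](c2ccccc2)(c2ccccc2)C(C)(C)C)[C@@H](O[Si](C)(C)C(C)(C)C)CCOCc2ccc(OC)cc2)[C@H]1[C@H](OC(=O)/C(C)=C/C)/C=C(\I)C | intermediate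
33 | C1 primary alcohol (32 without PMB) | C=C1C(=O)O[C@H](/C=C(/CO[Si](c2ccccc2)(c2ccccc2)C(C)(C)C)[C@@H](O[Si](C)(C)C(C)(C)C)CCO)[C@H]1[C@H](OC(=O)/C(C)=C/C)/C=C(\I)C | intermediate
34 | C1 aldehyde (seco iodo-aldehyde) | C=C1C(=O)O[C@H](/C=C(/CO[Si](c2ccccc2)(c2ccccc2)C(C)(C)C)[C@@H](O[Si](C)(C)C(C)(C)C)CC=O)[C@H]1[C@H](OC(=O)/C(C)=C/C)/C=C(\I)C | intermediate
35 | macrocyclic C1 alcohol, 3-O-TBS, 15-O-TBDPS, 8-O-tigloyl (C3, C6, C7, C8 as in the target; 1RS) | C=C1C(=O)O[C@@H]2/C=C(/CO[Si](c3ccccc3)(c3ccccc3)C(C)(C)C)[C@@H](O[Si](C)(C)C(C)(C)C)CC(O)/C(C)=C\[C@@H](OC(=O)/C(C)=C/C)[C@@H]12 | intermediate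
36 | macrocyclic (9Z)-1-ketone, 3-O-TBS, 15-O-TBDPS | C=C1C(=O)O[C@@H]2/C=C(/CO[Si](c3ccccc3)(c3ccccc3)C(C)(C)C)[C@@H](O[Si](C)(C)C(C)(C)C)CC(=O)/C(C)=C\[C@@H](OC(=O)/C(C)=C/C)[C@@H]12 | intermediate
37 | macrocyclic 3-hydroxy-1-ketone, 15-O-TBDPS | C=C1C(=O)O[C@@H]2/C=C(/CO[Si](c3ccccc3)(c3ccccc3)C(C)(C)C)[C@@H](O)CC(=O)/C(C)=C\[C@@H](OC(=O)/C(C)=C/C)[C@@H]12 | intermediate
38 | 15-O-TBDPS ether of the target (1S,3S,6R,7R,8R,4Z,9Z) | C=C1C(=O)O[C@@H]2/C=C(/CO[Si](c3ccccc3)(c3ccccc3)C(C)(C)C)[C@@H](OC(C)=O)C[C@H](O)/C(C)=C\[C@@H](OC(=O)/C(C)=C/C)[C@@H]12 | intermediate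
39 | target | C=C1C(=O)O[C@@H]2/C=C(/CO)[C@@H](OC(C)=O)C[C@H](O)/C(C)=C\[C@@H](OC(=O)/C(C)=C/C)[C@@H]12 | target

## Step count and risks

Total steps: 29. Longest linear sequence: 23 (steps 5–18, then 21–29, from prop-2-yn-1-ol).

Three steps most likely to fail:

1. Step 22, Mitsunobu inversion at the hindered allylic C8 next to a Michael-acceptor lactone (SN2′, ionisation or phosphine addition could compete). Fallback, from bromide 24 back to tiglate 32: convert 24 with hexabutylditin and catalytic Pd(PPh3)4 (THF, rt) into the allyltributylstannane F1. Add F1 to aldehyde 28 with BF3·OEt2 in CH2Cl2 at −78 °C; the open antiperiplanar transition state gives the syn-type adduct, the C8-epimeric alcohol F2, which already has the target C8 configuration. Acylate F2 with tiglic acid 31 under Yamaguchi conditions (2,4,6-trichlorobenzoyl chloride, Et3N, DMAP, toluene) with retention to reach 32.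

2. Step 25, NHK closure of the strained 10-membered ring (oligomerisation or protodeiodination). Fallback, from aldehyde 34 back to enone 36: Pinnick oxidation (NaClO2, NaH2PO4, 2-methylbut-2-ene) gives the seco acid F3. 2,2′-Dipyridyl disulfide/PPh3 converts it into the S-(pyridin-2-yl) thioester F4. Nickel-mediated reductive acyl coupling of the vinyl iodide onto the thioester (NiBr2·dtbbpy cat., Cp2ZrCl2, Zn, DMI, high dilution) closes the ring at the ketone oxidation level and gives 36 directly; intramolecular use of this coupling with a vinyl iodide is untested.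

3. Step 28, Evans–Tishchenko reduction inside the macrocycle (the ring may resist the six-membered hydride-transfer geometry; Sm could touch the enone or lactone; acetyl could migrate). Fallback, from hydroxy ketone 37 back to 38: acetylate O3 first (Ac2O, pyridine, cat. DMAP, 0 °C) to the β-acetoxy enone F5, then set C1 by reagent control with (R)-Me-CBS/catecholborane (toluene, −78 °C; alkenyl side as the large group gives 1S) to reach 38.

## Further compounds

F1 | step 22 | allyltributylstannane analogue of 24 | O=C1O[C@H](/C=C(/CO[Si](c2ccccc2)(c2ccccc2)C(C)(C)C)[C@@H](O[Si](C)(C)C(C)(C)C)CCOCc2ccc(OC)cc2)C=C1C[Sn](CCCC)(CCCC)CCCC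
F2 | step 22 | C8 epimer of 30 (free 8-OH in the target configuration) | C=C1C(=O)O[C@H](/C=C(/CO[Si](c2ccccc2)(c2ccccc2)C(C)(C)C)[C@@H](O[Si](C)(C)C(C)(C)C)CCOCc2ccc(OC)cc2)[C@H]1[C@H](O)/C=C(\I)C
F3 | step 25 | C1 carboxylic acid from 34 | C=C1C(=O)O[C@H](/C=C(/CO[Si](c2ccccc2)(c2ccccc2)C(C)(C)C)[C@@H](O[Si](C)(C)C(C)(C)C)CC(=O)O)[C@H]1[C@H](OC(=O)/C(C)=C/C)/C=C(\I)C
F4 | step 25 | S-(pyridin-2-yl) thioester of F3 | C=C1C(=O)O[C@H](/C=C(/CO[Si](c2ccccc2)(c2ccccc2)C(C)(C)C)[C@@H](O[Si](C)(C)C(C)(C)C)CC(=O)Sc2ccccn2)[C@H]1[C@H](OC(=O)/C(C)=C/C)/C=C(\I)C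
F5 | step 28 | 3-O-acetyl derivative of 37 (β-acetoxy enone) | C=C1C(=O)O[C@@H]2/C=C(/CO[Si](c3ccccc3)(c3ccccc3)C(C)(C)C)[C@@H](OC(C)=O)CC(=O)/C(C)=C\[C@@H](OC(=O)/C(C)=C/C)[C@@H]12
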